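## Retrosynthetic overview

1. Feature: in the benzene ring of unit A (the 7-hydroxy-6,8-dimethoxycoumarin), C8a carries the ring oxygen O1 and C6 carries a methoxy group. The two carbons are para, which is the 4-methoxyphenol pattern left by a chromium carbene benzannulation. C7 and C8 carry the two remaining oxygens.
2. Key disconnection: C5–C6, C4a–C8a, C8–C8a and O1–C2. One fragment is a trimethoxy-substituted vinylcarbene chromium complex, which supplies C6, C7, C8 and, from a CO ligand, C8a and O1. The other is a terminal (Z)-enyne ester that already bears unit B and supplies C5, C4a, C4, C3 and C2.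
3. An aldol condensation with a propynal would be expected to place the alkyne trans to the ester. The geometry is therefore set by another path: unit B coumarin-3-acetate, then α-formyl ester, then lithium-chelate (Z)-enol tosylate, then stereoretentive Sonogashira coupling.
4. Ring order: the pyranone ring of unit B is closed first, by a Perkin-type closure on a purchased benzene ring. The benzene ring and the pyranone ring of unit A are then closed together in the key step.
5. End game: the benzyl ethers are removed by hydrogenolysis first, because they would not survive AlCl3. AlCl3 then cleaves the central C7 methyl ether.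

Key step: step 9

Assumption: (Z)-1,2-dimethoxyethene is taken as purchasable. It is otherwise reached by loss of methanol from commercial 1,1,2-trimethoxyethane.

## Route

Step 1
Reactants: 1 (Z)-1,2-dimethoxyethene; 2 hexacarbonylchromium, Cr(CO)6
Product: 5 pentacarbonyl[(Z)-1,2-dimethoxyvinyl(methoxy)carbene]chromium, via (Z)-1,2-dimethoxyvinyllithium 3 (not isolated), via lithium acylchromate 4 (not isolated)
Conditions: 1 (1.2 equiv), t-BuLi (1.1 equiv), THF, −78 °C; Cr(CO)6, −78 → 0 °C; solvent exchange; Me3OBF4, CH2Cl2, 0 °C → rt, Ar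
Reagents that add atoms: trimethyloxonium tetrafluoroborate, C[O+](C)C.F[B-](F)(F)F
Why: α-Deprotonation of the enol ether with retention of geometry is followed by the Fischer carbene synthesis (vinyllithium addition to a CO ligand, then O-methylation of the acylate), a sequence known for α-alkoxyvinyllithiums such as 2-lithiodihydropyran, and the low temperature holds back loss of LiOMe, as supported by the stability of 2-lithio-1,4-dioxene, which has the same anti arrangement of lithium and β-oxygen.

Step 2
Reactants: 6 2,4,5-trihydroxybenzaldehyde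
Product: 7 4,5-bis(benzyloxy)-2-hydroxybenzaldehyde
Conditions: BnBr (2.05 equiv), K2CO3 (2.1 equiv), DMF, 0 °C → rt, Ar
Reagents that add atoms: benzyl bromide, BrCc1ccccc1
Why: In this Williamson etherification the 2-OH is hydrogen-bonded to the aldehyde and its phenoxide is delocalised into the carbonyl group, so two equivalents of BnBr should alkylate only O4 and O5.

Step 3
Reactants: 7 4,5-bis(benzyloxy)-2-hydroxybenzaldehyde; 8 succinic anhydride
Product: 9 2-[6,7-bis(benzyloxy)-2-oxo-2H-chromen-3-yl]acetic acid
Conditions: 8 (4 equiv, melt), disodium succinate (1 equiv), 160 °C, Ar; then 1 M HCl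
Reagents that add atoms: none
Why: In this Perkin-type condensation, known for salicylaldehydes and succinic anhydride, the phenol is acylated and the α-CH2 of the aryl ester condenses on the aldehyde within the molecule, so the pyranone ring of unit B closes with its cis geometry enforced, while excess anhydride holds back a second condensation of 9 with 7.

Step 4
Reactants: 9 2-[6,7-bis(benzyloxy)-2-oxo-2H-chromen-3-yl]acetic acid
Product: 10 methyl 2-[6,7-bis(benzyloxy)-2-oxo-2H-chromen-3-yl]acetate
Conditions: MeOH–toluene, cat. H2SO4, reflux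
Reagents that add atoms: methanol, CO
Why: This is a Fischer esterification, in which the aryl benzyl ethers are stable to catalytic acid and any opened lactone recloses because its alkene is cis.

Step 5
Reactants: 10 methyl 2-[6,7-bis(benzyloxy)-2-oxo-2H-chromen-3-yl]acetate
Product: 12 methyl (Z)-2-[6,7-bis(benzyloxy)-2-oxo-2H-chromen-3-yl]-3-hydroxyacrylate (α-formyl ester, chelated enol form), via enamino ester 11 (not isolated)
Conditions: Me2NCH(OMe)2 (3 equiv), DMF, 95 °C; then 2 M HCl, THF, rt
Reagents that add atoms: N,N-dimethylformamide dimethyl acetal, COC(OC)N(C)C; water, O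
Why: Aminomethylenation of an activated arylacetate-type CH2 with an amide acetal, followed by mild acid hydrolysis of the enamine, is a standard non-nucleophilic formylation that spares the lactone and the benzyl ethers.

Step 6
Reactants: 12 methyl (Z)-2-[6,7-bis(benzyloxy)-2-oxo-2H-chromen-3-yl]-3-hydroxyacrylate
Product: 13 methyl (Z)-2-[6,7-bis(benzyloxy)-2-oxo-2H-chromen-3-yl]-3-(tosyloxy)acrylate
Conditions: TsCl, TMEDA, LiCl, EtOAc–MeCN, 0 °C
Reagents that add atoms: p-toluenesulfonyl chloride, Cc1ccc(cc1)S(=O)(=O)Cl
Why: In this stereoselective enol tosylation of an α-formyl ester, Li+ holds the enolate oxygen and the ester carbonyl in a six-membered chelate, so sulfonylation should fix the oxygen cis to CO2Me under non-hydrolytic conditions.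

Step 7
Reactants: 13 methyl (Z)-2-[6,7-bis(benzyloxy)-2-oxo-2H-chromen-3-yl]-3-(tosyloxy)acrylate; 14 trimethylsilylacetylene
Product: 15 methyl (Z)-2-[6,7-bis(benzyloxy)-2-oxo-2H-chromen-3-yl]-5-(trimethylsilyl)pent-2-en-4-ynoate
Conditions: PdCl2(PPh3)2 (5 mol %), CuI (10 mol %), iPr2NEt, THF, 40 °C
Reagents that add atoms: none
Why: In this Sonogashira coupling of an acceptor-activated enol tosylate, oxidative addition to zerovalent palladium and reductive elimination both proceed with retention at the sp2 carbon, and the hindered tertiary amine cannot displace the tosylate by addition–elimination.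

Step 8
Reactants: 15 methyl (Z)-2-[6,7-bis(benzyloxy)-2-oxo-2H-chromen-3-yl]-5-(trimethylsilyl)pent-2-en-4-ynoate
Product: 16 methyl (Z)-2-[6,7-bis(benzyloxy)-2-oxo-2H-chromen-3-yl]pent-2-en-4-ynoate
Conditions: TBAF, AcOH (1:1), THF, 0 °C
Reagents that add atoms: none
Why: This is a fluoride-induced protodesilylation of an alkynylsilane, and the acetic acid buffer prevents conjugate addition, lactone opening and alkene isomerisation.

Step 9
Reactants: 5 pentacarbonyl[(Z)-1,2-dimethoxyvinyl(methoxy)carbene]chromium; 16 methyl (Z)-2-[6,7-bis(benzyloxy)-2-oxo-2H-chromen-3-yl]pent-2-en-4-ynoate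
Product: 19 6',7'-bis(benzyloxy)-6,7,8-trimethoxy-3,3'-bicoumarin (7-O-methyl-6',7'-di-O-benzylarteminorin C), via Cr(CO)3-bound phenol 17 (not isolated), via free phenol ester 18 (not isolated)
Conditions: 5 (1.5 equiv), THF (0.05 M), 50 °C, Ar; then air, CH2Cl2, rt; cat. PPTS, rt, to complete ring closure
Reagents that add atoms: none
Why: Proposed new method: loss of one CO from 5 lets the terminal alkyne of 16 bind and insert into the Cr=C bond with its substituted carbon next to chromium (C5–C6), a CO ligand then migrates to give a chromium-bound dienylketene (C4a–C8a), and electrocyclisation onto the CH(OMe) terminus (C8–C8a) followed by enolisation gives the η6-Cr(CO)3 complex 17 of a 4-methoxyphenol, which air releases as 18. The closest known reaction type is the Dötz benzannulation of alkenyl(methoxy)carbene chromium complexes with terminal alkynes, α-alkoxyvinyl (dihydropyranyl) complexes included, and what is new here is a vinyl group oxygenated on both carbons combined with an alkyne conjugated to an acceptor alkene. The benzene ring closes by six-electron electrocyclisation of the dienylketene, helped by the (Z)-vinyl group, which turns its hydrogen and not its methoxy group inward, and the pyranone ring closes by 6-exo-trig addition–elimination of the new phenol on the cis methyl ester (O1–C2) with loss of methanol, which also shields the electron-rich phenol from oxidation. The selectivity needed is the regiochemistry of alkyne insertion, and it is secured by the terminal alkyne, whose CH carbon bonds to the carbene carbon for steric reasons so that C4a ends beside C8a. The (Z)-alkene of 16 secures lactonisation and also holds the C3'=C4' bond of unit B trans to the ketene, so a second electrocyclisation mode is geometrically excluded. No stereocentre is formed.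

Step 10
Reactants: 19 6',7'-bis(benzyloxy)-6,7,8-trimethoxy-3,3'-bicoumarin
Product: 20 6',7'-dihydroxy-6,7,8-trimethoxy-3,3'-bicoumarin (7-O-methylarteminorin C)
Conditions: H2 (1 atm), 10% Pd/C, THF–MeOH, rt
Reagents that add atoms: none
Why: Hydrogenolysis of the aryl benzyl ethers is placed before the Lewis acid step because AlCl3 would itself strip the benzyl groups and release benzylating species, and the trisubstituted, conjugated C3=C4 bonds of both pyranone rings should not be reduced at atmospheric pressure.

Step 11
Reactants: 20 6',7'-dihydroxy-6,7,8-trimethoxy-3,3'-bicoumarin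
Product: 21 arteminorin C
Conditions: AlCl3 (6 equiv), ClCH2CH2Cl, rt → 40 °C; then 1 M HCl
Reagents that add atoms: none
Why: This Lewis acid cleavage of the middle ether of a 1,2,3-trimethoxyarene follows the pattern of 3,4,5-trimethoxybenzaldehyde going to syringaldehyde, since the C7 methoxy group is twisted out of plane by its neighbours, chelates aluminium with a flanking oxygen and is the only one para to C4a, so chloride should attack its methyl group first while the catechol is merely held as an aluminium catecholate until work-up.

## Compound list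

1 | (Z)-1,2-dimethoxyethene | CO/C=C\OC | starting material
2 | hexacarbonylchromium, Cr(CO)6 | O=C=[Cr](=C=O)(=C=O)(=C=O)(=C=O)=C=O | starting material
3 | (Z)-1,2-dimethoxyvinyllithium | [Li]/C(OC)=C/OC | intermediate
4 | lithium pentacarbonyl[(Z)-2,3-dimethoxyacryloyl]chromate | [Li+].[O-]C(=[Cr](=C=O)(=C=O)(=C=O)(=C=O)=C=O)/C(OC)=C/OC | intermediate
5 | pentacarbonyl[(Z)-1,2-dimethoxyvinyl(methoxy)carbene]chromium | COC(=[Cr](=C=O)(=C=O)(=C=O)(=C=O)=C=O)/C(OC)=C/OC | intermediate
6 | 2,4,5-trihydroxybenzaldehyde | O=Cc1cc(O)c(O)cc1O | starting material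
7 | 4,5-bis(benzyloxy)-2-hydroxybenzaldehyde | O=Cc1cc(OCc2ccccc2)c(OCc2ccccc2)cc1O | intermediate
8 | succinic anhydride | O=C1CCC(=O)O1 | starting material
9 | 2-[6,7-bis(benzyloxy)-2-oxo-2H-chromen-3-yl]acetic acid | OC(=O)Cc1cc2cc(OCc3ccccc3)c(OCc3ccccc3)cc2oc1=O | intermediate
10 | methyl 2-[6,7-bis(benzyloxy)-2-oxo-2H-chromen-3-yl]acetate | COC(=O)Cc1cc2cc(OCc3ccccc3)c(OCc3ccccc3)cc2oc1=O | intermediate
11 | methyl (E)-2-[6,7-bis(benzyloxy)-2-oxo-2H-chromen-3-yl]-3-(dimethylamino)acrylate (geometry lost on hydrolysis) | CN(C)/C=C(/C(=O)OC)c1cc2cc(OCc3ccccc3)c(OCc3ccccc3)cc2oc1=O | intermediate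
12 | methyl (Z)-2-[6,7-bis(benzyloxy)-2-oxo-2H-chromen-3-yl]-3-hydroxyacrylate | O/C=C(\C(=O)OC)c1cc2cc(OCc3ccccc3)c(OCc3ccccc3)cc2oc1=O | intermediate
13 | methyl (Z)-2-[6,7-bis(benzyloxy)-2-oxo-2H-chromen-3-yl]-3-(tosyloxy)acrylate | Cc1ccc(cc1)S(=O)(=O)O/C=C(\C(=O)OC)c1cc2cc(OCc3ccccc3)c(OCc3ccccc3)cc2oc1=O | intermediate
14 | trimethylsilylacetylene | C#C[Si](C)(C)C | starting material
15 | methyl (Z)-2-[6,7-bis(benzyloxy)-2-oxo-2H-chromen-3-yl]-5-(trimethylsilyl)pent-2-en-4-ynoate | C[Si](C)(C)C#C/C=C(\C(=O)OC)c1cc2cc(OCc3ccccc3)c(OCc3ccccc3)cc2oc1=O | intermediate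
16 | methyl (Z)-2-[6,7-bis(benzyloxy)-2-oxo-2H-chromen-3-yl]pent-2-en-4-ynoate | C#C/C=C(\C(=O)OC)c1cc2cc(OCc3ccccc3)c(OCc3ccccc3)cc2oc1=O | intermediate
17 | η6-tricarbonylchromium complex of 18 (metal on the new benzene ring, written as two parts) | COC(=O)/C(=C\c1cc(OC)c(OC)c(OC)c1O)c1cc2cc(OCc3ccccc3)c(OCc3ccccc3)cc2oc1=O.O=C=[Cr](=C=O)=C=O | intermediate
18 | methyl (Z)-2-[6,7-bis(benzyloxy)-2-oxo-2H-chromen-3-yl]-3-(2-hydroxy-3,4,5-trimethoxyphenyl)acrylate | COC(=O)/C(=C\c1cc(OC)c(OC)c(OC)c1O)c1cc2cc(OCc3ccccc3)c(OCc3ccccc3)cc2oc1=O | intermediate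
19 | 6',7'-bis(benzyloxy)-6,7,8-trimethoxy-3,3'-bicoumarin | COc1cc2cc(-c3cc4cc(OCc5ccccc5)c(OCc5ccccc5)cc4oc3=O)c(=O)oc2c(OC)c1OC | intermediate
20 | 6',7'-dihydroxy-6,7,8-trimethoxy-3,3'-bicoumarin | COc1cc2cc(-c3cc4cc(O)c(O)cc4oc3=O)c(=O)oc2c(OC)c1OC | intermediate
21 | arteminorin C | COc1cc2cc(-c3cc4cc(O)c(O)cc4oc3=O)c(=O)oc2c(OC)c1O | target

Total step count: 11
Longest linear sequence: 10 (steps 2 to 11)

## Steps most likely to fail

**Step 9.**
- The acceptor-conjugated alkyne may be taken up slowly.
- The donor-rich chromium vinylcarbene may close without CO insertion to a five-membered ring.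
- The electron-rich phenol may be oxidised before it lactonises.

The fallback uses known chemistry, sets out from acid 9 and comes back at 19. Commercial 2,3,4-trimethoxybenzaldehyde is taken by Dakin oxidation (H2O2, cat. H2SO4, MeOH) to 2,3,4-trimethoxyphenol F1. The only free ortho position of that phenol is formylated (MgCl2, Et3N, paraformaldehyde, MeCN, reflux) to give 2-hydroxy-3,4,5-trimethoxybenzaldehyde F2. Perkin–Oglialoro condensation of F2 with 9 (Ac2O, Et3N, 110 °C) then closes the pyranone ring of unit A on a ready-made benzene ring and gives 19.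

**Step 1.**
- The vinyllithium may lose lithium methoxide, because lithium stands anti to the β-methoxy group.
- The electron-rich carbene complex may decompose during isolation.

The fallback avoids any vinyllithium, sets out from 2 and comes back at 5.
- Methyl methoxyacetate is formylated with methyl formate and NaH to sodium (Z)-2,3-dimethoxy-3-oxoprop-1-en-1-olate F3.
- O-Methylation with Me2SO4 in DMF gives methyl (Z)-2,3-dimethoxyacrylate F4.
- LiOH in aqueous THF followed by acid gives (Z)-2,3-dimethoxyacrylic acid F5.
- (COCl)2 with cat. DMF gives (Z)-2,3-dimethoxyacryloyl chloride F6.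
- Separately, 2 is reduced with potassium graphite C8K (THF, −78 °C) to dipotassium pentacarbonylchromate F7.
- Acylation of F7 by F6 gives potassium pentacarbonyl[(Z)-2,3-dimethoxyacryloyl]chromate F8, and Me3OBF4 converts this to 5.

**Step 11.**
- Site selectivity may be lost through the aluminium phenolate chelate, which can pass the cleavage on to a flanking methyl ether.
- Conversion may stall because the aluminium catecholate dissolves poorly.

The fallback reverses the order of the end game and replaces chelation control with leaving-group control. It sets out from 19 and comes back at 21. Excess sodium ethanethiolate (NaSEt) in DMF at 100 °C attacks by SN2 the alkyl groups whose aryloxides are conjugated with a lactone carbonyl, namely the C7 methyl and the C7' benzyl group. After acidification this should give 6'-O-benzylarteminorin C F9. Any further loss of benzyl is harmless, and hydrogenolysis (H2, Pd/C, THF–MeOH) gives 21.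

## Further compounds

F1 | step 9 | 2,3,4-trimethoxyphenol | COc1ccc(O)c(OC)c1OC
F2 | step 9 | 2-hydroxy-3,4,5-trimethoxybenzaldehyde | COc1cc(C=O)c(O)c(OC)c1OC
F3 | step 1 | sodium (Z)-2,3-dimethoxy-3-oxoprop-1-en-1-olate | [Na+].[O-]/C=C(OC)/C(=O)OC
F4 | step 1 | methyl (Z)-2,3-dimethoxyacrylate | COC(=O)/C(OC)=C/OC
F5 | step 1 | (Z)-2,3-dimethoxyacrylic acid | OC(=O)/C(OC)=C/OC
F6 | step 1 | (Z)-2,3-dimethoxyacryloyl chloride | ClC(=O)/C(OC)=C/OC
F7 | step 1 | dipotassium pentacarbonylchromate, K2Cr(CO)5 | [K+].[K+].O=C=[Cr-2](=C=O)(=C=O)(=C=O)=C=O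
F8 | step 1 | potassium pentacarbonyl[(Z)-2,3-dimethoxyacryloyl]chromate | [K+].[O-]C(=[Cr](=C=O)(=C=O)(=C=O)(=C=O)=C=O)/C(OC)=C/OC
F9 | step 11 | 6'-O-benzylarteminorin C | COc1cc2cc(-c3cc4cc(OCc5ccccc5)c(O)cc4oc3=O)c(=O)oc2c(OC)c1O
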